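**Plan**

1. Numbering: ring C1 (carbinol), C3 (Br), C4 (Cl, CH3); side chain C1′H2=C2′–C3′–C4′–C5′(OH)–C6′(CH3)=C7′H2. The enabling feature is the secondary carbinol C5′ next to the C6′=C7′ isopropenyl alkene, remote from the cyclohexane ring: it is the 1,3-transposed form of a C5′–C6′ oxirane bearing a C7′ hydroxymethyl group, i.e. of an (E)-2-methylalk-2-en-1-ol.
2. Retrosynthetic cuts: the C5′(OH)–C6′=C7′ unit back to the oxirane (transposition); the oxirane C5′–O and C6′–O bonds (asymmetric epoxidation); C1′=C2′ (methylenation); C2′–C3′ (Grignard addition to a C1 carbaldehyde); C4–Cl, then C3–Br and C4–O (opening and formation of a C1–O–C4 ether bridge); C1–C2 and C5–C6 (Diels–Alder).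
3. Forward order: the cyclohexene ring is made first from isoprene and 2-bromoacrolein; a 7-oxabicyclo[2.2.1]heptane bridge is closed and reopened to place Br and Cl; the C7 chain is joined at C2′; the oxirane is formed last and opened again.
4. Stereochemistry: C1 from the catalyst-controlled Diels–Alder reaction (inverted once in the spiro-epoxide closure); C3 and C4 relayed from C1 through the ether bridge (anti bromoetherification, then chloride entry with retention via the bromonium ion); C5′ from D-(−)-diisopropyl tartrate; the C5′=C6′ geometry from E-selective SeO2 oxidation.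

Key step: step 15

Remark (assumption): the (S)-tryptophan-derived oxazaborolidinone is taken to expose the re face of C-α of 2-bromoacrolein to isoprene as it does to cyclopentadiene; the sense is to be confirmed on 3, and the mirror-image catalyst would be used if it were opposite. 2-Bromoacrolein is treated as a purchasable reagent.

**Route**

Step 1
Reactants: 1 isoprene; 2 2-bromoacrolein
Product: 3 (1R)-1-bromo-4-methylcyclohex-3-ene-1-carbaldehyde
Conditions: (S)-N-tosyltryptophan-derived B-butyl-1,3,2-oxazaborolidin-5-one (10 mol%), isoprene (4 equiv), CH2Cl2, −78 °C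
Reagents that add atoms: none
Why: Catalytic enantioselective Diels–Alder reaction in which the boron Lewis acid binds the aldehyde, the indole covers one face of the s-cis dienophile and isoprene should add to the open re face of C-α with "para" orientation, which sets C1 as (R) and places the methyl group on C4.

Step 2
Reactants: 3 (1R)-1-bromo-4-methylcyclohex-3-ene-1-carbaldehyde
Product: 5 (3S)-6-methyl-1-oxaspiro[2.5]oct-5-ene, via bromohydrin 4 (not isolated)
Conditions: NaBH4, MeOH, 0 °C; then 2 M aq NaOH, rt; pentane extraction (volatile)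
Reagents that add atoms: none
Why: Borohydride reduction followed by base-induced halohydrin-to-epoxide closure (intramolecular SN2, 3-exo-tet) replaces the C1–Br bond by a C1–O bond with inversion, which puts the oxygen on the ring face the target requires.

Step 3
Reactants: 5 (3S)-6-methyl-1-oxaspiro[2.5]oct-5-ene
Product: 6 [(1S)-1-hydroxy-4-methylcyclohex-3-en-1-yl]methyl benzoate
Conditions: PhCO2H (1.5 equiv), PhCO2Cs (0.2 equiv), DMF, 80 °C
Reagents that add atoms: benzoic acid, O=C(O)c1ccccc1
Why: Carboxylate opening of a 2,2-disubstituted epoxide under basic buffering is an SN2 reaction at the CH2 terminus, so C1 and its C–O bond are untouched and the primary oxygen is masked as a benzoate that tolerates NBS and TiCl4.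

Step 4
Reactants: 6 [(1S)-1-hydroxy-4-methylcyclohex-3-en-1-yl]methyl benzoate
Product: 7 [(1S,3R,4R)-3-bromo-4-methyl-7-oxabicyclo[2.2.1]heptan-1-yl]methyl benzoate
Conditions: NBS (1.1 equiv), CH2Cl2, 0 °C, dark
Reagents that add atoms: N-bromosuccinimide, O=C1CCC(=O)N1Br
Why: Bromoetherification (transannular halocyclisation of a cyclohex-3-en-1-ol) in which only the bromonium ion on the face opposite the C1 hydroxyl can be captured and the oxygen attacks tertiary C4 through a boat, so anti addition fixes C4–O syn and C3–Br anti to the C1 oxygen.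

Step 5
Reactants: 7 [(1S,3R,4R)-3-bromo-4-methyl-7-oxabicyclo[2.2.1]heptan-1-yl]methyl benzoate
Product: 8 [(1S,3R,4R)-3-bromo-4-chloro-1-hydroxy-4-methylcyclohexyl]methyl benzoate
Conditions: TiCl4 (1.5 equiv), CH2Cl2, −78 → −30 °C; then ice-water
Reagents that add atoms: titanium tetrachloride, Cl[Ti](Cl)(Cl)Cl
Why: Lewis-acid cleavage of a bridged tertiary ether with chloride capture, in which titanium coordination ionises the C4–O bond (C1–O is deactivated by the adjacent acyloxymethyl group), the antiperiplanar endo bromine re-forms the bromonium ion and chloride opens it at tertiary C4 anti to bromine, so that Cl enters on the face the oxygen has left (net retention) and trans to Br.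

Step 6
Reactants: 8 [(1S,3R,4R)-3-bromo-4-chloro-1-hydroxy-4-methylcyclohexyl]methyl benzoate
Product: 9 {(1S,3R,4R)-3-bromo-4-chloro-4-methyl-1-[(triethylsilyl)oxy]cyclohexyl}methyl benzoate
Conditions: TESOTf (1.5 equiv), 2,6-lutidine (3 equiv), CH2Cl2, −78 → 0 °C
Reagents that add atoms: triethylsilyl trifluoromethanesulfonate, CC[Si](CC)(CC)OS(=O)(=O)C(F)(F)F
Why: Silyl triflate silylation of a hindered tertiary alcohol protects C1–OH against alkoxide-driven fragmentation in the organometallic steps that follow and touches no stereocentre.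

Step 7
Reactants: 9 {(1S,3R,4R)-3-bromo-4-chloro-4-methyl-1-[(triethylsilyl)oxy]cyclohexyl}methyl benzoate
Product: 10 {(1S,3R,4R)-3-bromo-4-chloro-4-methyl-1-[(triethylsilyl)oxy]cyclohexyl}methanol
Conditions: DIBAL-H (2.5 equiv), CH2Cl2, −78 °C; Rochelle salt work-up
Reagents that add atoms: none
Why: DIBAL-H reduction cleaves the benzoate to the primary alcohol at low temperature without base, which spares the alkyl halides and disfavours 1,2-migration of the silyl group.

Step 8
Reactants: 10 {(1S,3R,4R)-3-bromo-4-chloro-4-methyl-1-[(triethylsilyl)oxy]cyclohexyl}methanol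
Product: 11 (1S,3R,4R)-3-bromo-4-chloro-4-methyl-1-[(triethylsilyl)oxy]cyclohexane-1-carbaldehyde
Conditions: Dess–Martin periodinane, CH2Cl2, rt
Reagents that add atoms: none
Why: Dess–Martin oxidation converts the neopentyl-type primary alcohol into an aldehyde that has no α-hydrogen and so cannot enolise or epimerise.

Step 9
Reactants: 12 5-bromo-2-methylpent-2-ene
Product: 13 (2E)-5-bromo-2-methylpent-2-en-1-ol
Conditions: SeO2 (0.2 equiv), t-BuOOH (2 equiv), salicylic acid (cat.), CH2Cl2, rt
Reagents that add atoms: selenium dioxide, O=[Se]=O; tert-butyl hydroperoxide, CC(C)(C)OO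
Why: Selenium dioxide allylic oxidation (ene reaction, then [2,3]-sigmatropic shift) of a gem-dimethyl trisubstituted alkene hydroxylates the methyl group trans to the chain, which gives the (E)-allylic alcohol the epoxidation needs.

Step 10
Reactants: 13 (2E)-5-bromo-2-methylpent-2-en-1-ol
Product: 14 {[(2E)-5-bromo-2-methylpent-2-en-1-yl]oxy}(tert-butyl)dimethylsilane
Conditions: TBSCl, imidazole, CH2Cl2, rt
Reagents that add atoms: tert-butyldimethylsilyl chloride, CC(C)(C)[Si](C)(C)Cl
Why: Standard silylation of a primary alcohol masks the hydroxyl so that the bromide can be converted into a Grignard reagent.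

Step 11
Reactants: 14 {[(2E)-5-bromo-2-methylpent-2-en-1-yl]oxy}(tert-butyl)dimethylsilane; 11 (1S,3R,4R)-3-bromo-4-chloro-4-methyl-1-[(triethylsilyl)oxy]cyclohexane-1-carbaldehyde
Product: 16 (4E)-1-{(1S,3R,4R)-3-bromo-4-chloro-4-methyl-1-[(triethylsilyl)oxy]cyclohexyl}-6-[(tert-butyldimethylsilyl)oxy]-5-methylhex-4-en-1-ol as a mixture of carbinol epimers, via Grignard reagent 15 (not isolated)
Conditions: Mg, I2 (cat.), THF, 35 °C; then 11, THF, −78 → −30 °C; cold aq NH4Cl
Reagents that add atoms: none
Why: Magnesium insertion into the primary homoallylic bromide and Grignard addition to the non-enolisable aldehyde form the C2′–C3′ bond; the new carbinol centre is oxidised in the next step, so its configuration is irrelevant, and the cold quench keeps the triethylsilyl group on the tertiary oxygen.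

Step 12
Reactants: 16 (4E)-1-{(1S,3R,4R)-3-bromo-4-chloro-4-methyl-1-[(triethylsilyl)oxy]cyclohexyl}-6-[(tert-butyldimethylsilyl)oxy]-5-methylhex-4-en-1-ol
Product: 17 (4E)-1-{(1S,3R,4R)-3-bromo-4-chloro-4-methyl-1-[(triethylsilyl)oxy]cyclohexyl}-6-[(tert-butyldimethylsilyl)oxy]-5-methylhex-4-en-1-one
Conditions: Dess–Martin periodinane, pyridine, CH2Cl2, rt
Reagents that add atoms: none
Why: Dess–Martin oxidation of the secondary alcohol gives the ketone under buffered conditions that leave both silyl ethers, the halides and the trisubstituted alkene intact.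

Step 13
Reactants: 17 (4E)-1-{(1S,3R,4R)-3-bromo-4-chloro-4-methyl-1-[(triethylsilyl)oxy]cyclohexyl}-6-[(tert-butyldimethylsilyl)oxy]-5-methylhex-4-en-1-one
Product: 18 tert-butyl{[(2E)-6-{(1S,3R,4R)-3-bromo-4-chloro-4-methyl-1-[(triethylsilyl)oxy]cyclohexyl}-2-methylhepta-2,6-dien-1-yl]oxy}dimethylsilane
Conditions: Tebbe reagent (2 equiv), pyridine (cat.), THF/toluene, −40 °C → rt; aq NaOH quench
Reagents that add atoms: Tebbe reagent, C[Al-]1(C)C[Ti](C2C=CC=C2)(C2C=CC=C2)[Cl+]1 (cyclopentadienyl rings drawn σ-bonded)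
Why: Tebbe methylenation (titanium methylidene [2+2] cycloaddition and cycloreversion) converts hindered, enolisable ketones into 1,1-disubstituted alkenes without base, so the halides are not eliminated.

Step 14
Reactants: 18 tert-butyl{[(2E)-6-{(1S,3R,4R)-3-bromo-4-chloro-4-methyl-1-[(triethylsilyl)oxy]cyclohexyl}-2-methylhepta-2,6-dien-1-yl]oxy}dimethylsilane
Product: 19 (1S,3R,4R)-3-bromo-4-chloro-1-[(5E)-7-hydroxy-6-methylhepta-1,5-dien-2-yl]-4-methylcyclohexan-1-ol
Conditions: HF·pyridine, pyridine, THF, 0 °C → rt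
Reagents that add atoms: none
Why: Fluoride-mediated desilylation with buffered HF·pyridine removes the primary TBS and the tertiary TES ether together without acid strong enough to ionise the tertiary allylic alcohol or the tertiary chloride.

Step 15
Reactants: 19 (1S,3R,4R)-3-bromo-4-chloro-1-[(5E)-7-hydroxy-6-methylhepta-1,5-dien-2-yl]-4-methylcyclohexan-1-ol
Product: 20 (1S,3R,4R)-3-bromo-4-chloro-1-{4-[(2R,3R)-3-(hydroxymethyl)-3-methyloxiran-2-yl]but-1-en-2-yl}-4-methylcyclohexan-1-ol
Conditions: Ti(OiPr)4 (0.2 equiv), D-(−)-diisopropyl tartrate (0.25 equiv), t-BuOOH (2 equiv, anhydrous in decane), 4 Å MS, CH2Cl2, −20 °C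
Reagents that add atoms: tert-butyl hydroperoxide, CC(C)(C)OO
Why: The primary allylic alcohol and the hydroperoxide exchange onto the dimeric titanium–tartrate complex and the bound peroxide oxygen is passed in one concerted step to the C5′=C6′ π bond, so both C–O bonds of the oxirane form together (Sharpless asymmetric epoxidation of an (E)-2-methylalk-2-en-1-ol, a standard substrate class). The three-membered ring closes by syn [2+1] oxygen-atom transfer, so the E geometry becomes the trans relationship of C4′ and C7′ on the oxirane. Both new stereocentres, C5′ and C6′, are fixed by the tartrate: D-(−)-DIPT directs oxygen to the face that gives the (2R,3R)-epoxy alcohol, the same sense as for simple (E)-alkenols, and the nearest ring stereocentre (C1, four bonds from C5′) cannot bias the face. The step needs enantioface control, which is reagent-based, and chemoselectivity over the C1′=C2′ alkene, which is secured because a 1,1-disubstituted alkene beside a tertiary carbinol is epoxidised far more slowly than a trisubstituted alkene carrying a primary hydroxymethyl group. The bromide, the chloride and the free tertiary alcohol are inert at −20 °C, and the low titanium loading keeps the C1 hydroxyl from opening the new oxirane. Because the C5′–O bond made here survives the transposition, C5′ of the target is obtained as (R).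

Step 16
Reactants: 20 (1S,3R,4R)-3-bromo-4-chloro-1-{4-[(2R,3R)-3-(hydroxymethyl)-3-methyloxiran-2-yl]but-1-en-2-yl}-4-methylcyclohexan-1-ol
Product: 21 (2S,3R)-3-{3-[(1S,3R,4R)-3-bromo-4-chloro-1-hydroxy-4-methylcyclohexyl]but-3-en-1-yl}-2-methyloxirane-2-carbaldehyde
Conditions: Dess–Martin periodinane, pyridine, CH2Cl2, 0 °C → rt
Reagents that add atoms: none
Why: Dess–Martin oxidation of a 2,3-epoxy alcohol gives the epoxy aldehyde without touching the tertiary alcohol; the pyridine buffer prevents acid opening of the oxirane and C6′ is quaternary, so nothing can epimerise (the descriptor at C6′ changes only through CIP priorities).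

Step 17
Reactants: 21 (2S,3R)-3-{3-[(1S,3R,4R)-3-bromo-4-chloro-1-hydroxy-4-methylcyclohexyl]but-3-en-1-yl}-2-methyloxirane-2-carbaldehyde
Product: 24 (1S,3R,4R)-3-bromo-4-chloro-1-[(5R)-5-hydroxy-6-methylhepta-1,6-dien-2-yl]-4-methylcyclohexan-1-ol, via epoxy hydrazone 22 (not isolated), via hydroxy alkenyldiazene 23 (not isolated)
Conditions: N2H4·H2O (3 equiv), AcOH (0.5 equiv), MeOH, 0 °C → rt, under argon
Reagents that add atoms: none
Why: Wharton transposition in which the hydrazone tautomerises with opening of the C6′–O bond to an alkenyldiazene that loses N2, which moves the alkene to C6′=C7′ and leaves the C5′–O bond and its (R) configuration untouched.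

**Compound list**

1 | isoprene | C=CC(C)=C | starting material
2 | 2-bromoacrolein (2-bromoprop-2-enal) | C=C(Br)C=O | starting material
3 | (1R)-1-bromo-4-methylcyclohex-3-ene-1-carbaldehyde | Br[C@]1(C=O)CCC(C)=CC1 | intermediate
4 | [(1R)-1-bromo-4-methylcyclohex-3-en-1-yl]methanol (bromohydrin) | Br[C@]1(CO)CCC(C)=CC1 | intermediate (not isolated)
5 | (3S)-6-methyl-1-oxaspiro[2.5]oct-5-ene | C1O[C@]12CCC(C)=CC2 | intermediate
6 | [(1S)-1-hydroxy-4-methylcyclohex-3-en-1-yl]methyl benzoate | O=C(OC[C@]1(O)CCC(C)=CC1)c1ccccc1 | intermediate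
7 | [(1S,3R,4R)-3-bromo-4-methyl-7-oxabicyclo[2.2.1]heptan-1-yl]methyl benzoate | O=C(OC[C@]1(O2)CC[C@]2(C)[C@H](Br)C1)c1ccccc1 | intermediate
8 | [(1S,3R,4R)-3-bromo-4-chloro-1-hydroxy-4-methylcyclohexyl]methyl benzoate | O=C(OC[C@]1(O)CC[C@@](C)(Cl)[C@H](Br)C1)c1ccccc1 | intermediate
9 | {(1S,3R,4R)-3-bromo-4-chloro-4-methyl-1-[(triethylsilyl)oxy]cyclohexyl}methyl benzoate | O=C(OC[C@]1(O[Si](CC)(CC)CC)CC[C@@](C)(Cl)[C@H](Br)C1)c1ccccc1 | intermediate
10 | {(1S,3R,4R)-3-bromo-4-chloro-4-methyl-1-[(triethylsilyl)oxy]cyclohexyl}methanol | OC[C@]1(O[Si](CC)(CC)CC)CC[C@@](C)(Cl)[C@H](Br)C1 | intermediate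
11 | (1S,3R,4R)-3-bromo-4-chloro-4-methyl-1-[(triethylsilyl)oxy]cyclohexane-1-carbaldehyde | O=C[C@]1(O[Si](CC)(CC)CC)CC[C@@](C)(Cl)[C@H](Br)C1 | intermediate
12 | 5-bromo-2-methylpent-2-ene | CC(C)=CCCBr | starting material
13 | (2E)-5-bromo-2-methylpent-2-en-1-ol | OC/C(C)=C/CCBr | intermediate
14 | {[(2E)-5-bromo-2-methylpent-2-en-1-yl]oxy}(tert-butyl)dimethylsilane | CC(C)(C)[Si](C)(C)OC/C(C)=C/CCBr | intermediate
15 | {(3E)-5-[(tert-butyldimethylsilyl)oxy]-4-methylpent-3-en-1-yl}magnesium bromide (Grignard reagent) | CC(C)(C)[Si](C)(C)OC/C(C)=C/CC[Mg]Br | intermediate (not isolated)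
16 | (4E)-1-{(1S,3R,4R)-3-bromo-4-chloro-4-methyl-1-[(triethylsilyl)oxy]cyclohexyl}-6-[(tert-butyldimethylsilyl)oxy]-5-methylhex-4-en-1-ol (both carbinol epimers) | CC(C)(C)[Si](C)(C)OC/C(C)=C/CCC(O)[C@]1(O[Si](CC)(CC)CC)CC[C@@](C)(Cl)[C@H](Br)C1 | intermediate
17 | (4E)-1-{(1S,3R,4R)-3-bromo-4-chloro-4-methyl-1-[(triethylsilyl)oxy]cyclohexyl}-6-[(tert-butyldimethylsilyl)oxy]-5-methylhex-4-en-1-one | CC(C)(C)[Si](C)(C)OC/C(C)=C/CCC(=O)[C@]1(O[Si](CC)(CC)CC)CC[C@@](C)(Cl)[C@H](Br)C1 | intermediate
18 | tert-butyl{[(2E)-6-{(1S,3R,4R)-3-bromo-4-chloro-4-methyl-1-[(triethylsilyl)oxy]cyclohexyl}-2-methylhepta-2,6-dien-1-yl]oxy}dimethylsilane | CC(C)(C)[Si](C)(C)OC/C(C)=C/CCC(=C)[C@]1(O[Si](CC)(CC)CC)CC[C@@](C)(Cl)[C@H](Br)C1 | intermediate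
19 | (1S,3R,4R)-3-bromo-4-chloro-1-[(5E)-7-hydroxy-6-methylhepta-1,5-dien-2-yl]-4-methylcyclohexan-1-ol | OC/C(C)=C/CCC(=C)[C@]1(O)CC[C@@](C)(Cl)[C@H](Br)C1 | intermediate
20 | (1S,3R,4R)-3-bromo-4-chloro-1-{4-[(2R,3R)-3-(hydroxymethyl)-3-methyloxiran-2-yl]but-1-en-2-yl}-4-methylcyclohexan-1-ol | OC[C@@]1(C)O[C@@H]1CCC(=C)[C@]2(O)CC[C@@](C)(Cl)[C@H](Br)C2 | intermediate
21 | (2S,3R)-3-{3-[(1S,3R,4R)-3-bromo-4-chloro-1-hydroxy-4-methylcyclohexyl]but-3-en-1-yl}-2-methyloxirane-2-carbaldehyde | O=C[C@@]1(C)O[C@@H]1CCC(=C)[C@]2(O)CC[C@@](C)(Cl)[C@H](Br)C2 | intermediate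
22 | hydrazone of 21 (epoxy hydrazone) | NN=C[C@@]1(C)O[C@@H]1CCC(=C)[C@]2(O)CC[C@@](C)(Cl)[C@H](Br)C2 | intermediate (not isolated)
23 | (1S,3R,4R)-3-bromo-4-chloro-1-[(5R)-7-diazenyl-5-hydroxy-6-methylhepta-1,6-dien-2-yl]-4-methylcyclohexan-1-ol (hydroxy alkenyldiazene) | N=NC=C(C)[C@H](O)CCC(=C)[C@]1(O)CC[C@@](C)(Cl)[C@H](Br)C1 | intermediate (not isolated)
24 | (1S,3R,4R)-3-bromo-4-chloro-1-[(5R)-5-hydroxy-6-methylhepta-1,6-dien-2-yl]-4-methylcyclohexan-1-ol | C=C(C)[C@H](O)CCC(=C)[C@]1(O)CC[C@@](C)(Cl)[C@H](Br)C1 | target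

**Step count and risks**

Total: 17 steps. Longest linear sequence: 15 steps (steps 1–8 and 11–17); steps 9–10 prepare the side-chain bromide.

Steps most likely to fail:

1. Step 5 (ether opening). Ionisation of the bridge may occur without bromine participation, which would erode stereocontrol at C4, or the tertiary chloride may lose HCl under the Lewis acid. Fallback, setting out from 6 and returning at 9: the tertiary hydroxyl of 6 is silylated (TESOTf, 2,6-lutidine) to give [(1S)-4-methyl-1-[(triethylsilyl)oxy]cyclohex-3-en-1-yl]methyl benzoate F1. Its ring alkene is then bromochlorinated intermolecularly in the Markovnikov sense (NBS with a soluble chloride source such as Me3SiCl, CH2Cl2, −78 °C). This should give 9 together with its trans-diaxial-addition diastereomer {(1S,3S,4S)-3-bromo-4-chloro-4-methyl-1-[(triethylsilyl)oxy]cyclohexyl}methyl benzoate F2, which is removed by chromatography. Steps 4–6 are bypassed, and facial control is replaced by separation.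

2. Step 17 (Wharton transposition). The hydrazone may fragment incompletely, cyclise to a pyrazoline, or the alkenes may be reduced by diimide formed from hydrazine and traces of air; hydrazine may also attack the halides. Fallback, setting out from 20 and returning at 24: the primary hydroxyl of 20 is converted into the iodide (I2, PPh3, imidazole, CH2Cl2, 0 °C) to give (1S,3R,4R)-3-bromo-4-chloro-1-{4-[(2R,3S)-3-(iodomethyl)-3-methyloxiran-2-yl]but-1-en-2-yl}-4-methylcyclohexan-1-ol F3. Reductive ring opening with activated zinc (EtOH, rt to 40 °C) then expels the oxirane oxygen onto C5′ and forms the C6′=C7′ alkene, giving 24 directly. Step 16 is bypassed.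

3. Step 13 (methylenation). The titanium methylidene may add slowly to the ketone flanked by the quaternary silyloxy carbon, so that enolisation or Lewis-acid loss of a silyl ether competes. Fallback, setting out from 17 and returning at 19: Me3SiCH2Li/CeCl3 (THF, −78 °C) is added to the ketone to give the β-hydroxysilane (5E)-2-{(1S,3R,4R)-3-bromo-4-chloro-4-methyl-1-[(triethylsilyl)oxy]cyclohexyl}-7-[(tert-butyldimethylsilyl)oxy]-6-methyl-1-(trimethylsilyl)hept-5-en-2-ol F4. Treatment with HF·pyridine in THF should then effect the acid-type Peterson elimination to the C1′=C2′ alkene and remove both silyl ethers in the same operation, giving 19. Steps 13 and 14 are replaced.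

**Further compounds**

F1 | step 5 | [(1S)-4-methyl-1-[(triethylsilyl)oxy]cyclohex-3-en-1-yl]methyl benzoate | O=C(OC[C@]1(O[Si](CC)(CC)CC)CCC(C)=CC1)c1ccccc1
F2 | step 5 | {(1S,3S,4S)-3-bromo-4-chloro-4-methyl-1-[(triethylsilyl)oxy]cyclohexyl}methyl benzoate | O=C(OC[C@]1(O[Si](CC)(CC)CC)CC[C@](C)(Cl)[C@@H](Br)C1)c1ccccc1
F3 | step 17 | (1S,3R,4R)-3-bromo-4-chloro-1-{4-[(2R,3S)-3-(iodomethyl)-3-methyloxiran-2-yl]but-1-en-2-yl}-4-methylcyclohexan-1-ol | IC[C@@]1(C)O[C@@H]1CCC(=C)[C@]2(O)CC[C@@](C)(Cl)[C@H](Br)C2
F4 | step 13 | (5E)-2-{(1S,3R,4R)-3-bromo-4-chloro-4-methyl-1-[(triethylsilyl)oxy]cyclohexyl}-7-[(tert-butyldimethylsilyl)oxy]-6-methyl-1-(trimethylsilyl)hept-5-en-2-ol | CC(C)(C)[Si](C)(C)OC/C(C)=C/CCC(O)(C[Si](C)(C)C)[C@]1(O[Si](CC)(CC)CC)CC[C@@](C)(Cl)[C@H](Br)C1
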